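**Retrosynthetic overview**

1. Target 16 comes from the 5,7-dibenzyl ether 15 by O-debenzylation; ring C of 15 is opened at C4–C4a, which leads back to the 3-aryloxy-3-phenylpropanoic acid 13 (intramolecular Friedel–Crafts acylation in the forward sense).
2. The CH2 bridge between C8 and the pyranone is traced to an arene formyl carbon: reductive Knoevenagel alkylation of pyranone 5 at its C3 by aldehyde 10.
3. The O1–C2 ether of 10 is made by Mitsunobu inversion between phenol 7 and the (R)-β-hydroxy ester 9 (asymmetric hydrogenation of keto ester 8); pyranone 5 comes from pentan-3-one and malonyl dichloride.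
4. Ring order: the pyranone ring is built first, ring A is bought as aldehyde 6, and ring C is closed last.
5. Structural feature used: the bridge sits on C8 of ring A, the neighbour of C8a and therefore of O1. With the O1–C2 ether in place and C8 already substituted, C4a is the only unsubstituted carbon flanking that oxygen, so an acyl chain hung from O1 can close only to the 8-linked flavanone; the 6-linked isomer is excluded by connectivity.

Key step: step 8

Remark: atoms are numbered as in a flavanone (O1, C2, C3, C4, C4a, C5 to C8, C8a). The only stereocentre is C2, of (S) configuration. The sense of induction in step 4 is assigned by analogy with other β-keto esters and would be checked by chiral HPLC before the material is carried on.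

**Route**

Step 1
Reactants: 1 pentan-3-one
Product: 2 3-(trimethylsilyloxy)pent-2-ene (E/Z mixture)
Conditions: Me3SiCl, Et3N, DMF, 80 °C
Reagents that add atoms: chlorotrimethylsilane C[Si](C)(C)Cl
Why: Silyl enol ether formation under equilibrating conditions; the ketone is symmetrical, so only one regioisomer can form and the alkene geometry does not matter for the next step.

Step 2
Reactants: 2 3-(trimethylsilyloxy)pent-2-ene; 3 malonyl dichloride
Product: 5 6-ethyl-4-hydroxy-5-methyl-2H-pyran-2-one, via 4-methyl-3,5-dioxoheptanoyl chloride 4 (not isolated)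
Conditions: Et2O, −78 °C → rt
Reagents that add atoms: none
Why: Acylative pyranone synthesis from a silyl enol ether: C-acylation at the methyl-bearing enol carbon by one acyl chloride gives 4, whose enol oxygen then closes onto the second acyl chloride (O-acylative lactonisation), which places methyl at C5 and ethyl at C6.

Step 3
Reactants: 6 2,4,6-trihydroxybenzaldehyde
Product: 7 2,4-bis(benzyloxy)-6-hydroxybenzaldehyde
Conditions: BnBr (2.1 equiv), K2CO3, DMF, rt
Reagents that add atoms: benzyl bromide BrCc1ccccc1
Why: Williamson etherification; the 4-OH and one of the two equivalent 2-OH groups are alkylated, while the last hydroxyl is held in a hydrogen bond to the formyl group and reacts slowest, so two equivalents of bromide should stop at the bis-ether.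

Step 4
Reactants: 8 tert-butyl 3-oxo-3-phenylpropanoate
Product: 9 tert-butyl (R)-3-hydroxy-3-phenylpropanoate
Conditions: [RuCl(p-cymene)((S)-SEGPHOS)]Cl (0.5 mol%), H2 (30 atm), EtOH, 50 °C
Reagents that add atoms: none
Why: Noyori asymmetric hydrogenation of a β-keto ester; chelation of ketone and ester oxygens to the ruthenium hydride bearing the (S)-diphosphine directs hydride to one carbonyl face and should give the (R)-carbinol (the descriptor is opposite to that of alkyl β-keto esters with the same ligand only because phenyl outranks CH2CO2tBu).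

Step 5
Reactants: 7 2,4-bis(benzyloxy)-6-hydroxybenzaldehyde; 9 tert-butyl (R)-3-hydroxy-3-phenylpropanoate
Product: 10 tert-butyl (S)-3-[3,5-bis(benzyloxy)-2-formylphenoxy]-3-phenylpropanoate
Conditions: PPh3, DIAD (added last, slowly), toluene, −20 °C → rt
Reagents that add atoms: none
Why: Mitsunobu etherification; the acidic chelated phenol protonates the betaine and its phenoxide displaces the oxyphosphonium group in an SN2 step with inversion, which turns the (R)-carbinol into the (S)-aryl ether carbon that becomes C2.

Step 6
Reactants: 10 tert-butyl (S)-3-[3,5-bis(benzyloxy)-2-formylphenoxy]-3-phenylpropanoate; 5 6-ethyl-4-hydroxy-5-methyl-2H-pyran-2-one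
Product: 12 tert-butyl (S)-3-[3,5-bis(benzyloxy)-2-[(6-ethyl-4-hydroxy-5-methyl-2-oxo-2H-pyran-3-yl)methyl]phenoxy]-3-phenylpropanoate, via arylidene pyrandione 11 (not isolated)
Conditions: L-proline (20 mol%), diethyl 2,6-dimethyl-1,4-dihydropyridine-3,5-dicarboxylate (Hantzsch ester, 1.2 equiv), CH2Cl2/EtOH, rt → 40 °C
Reagents that add atoms: none
Why: Organocatalytic three-component reductive Knoevenagel alkylation; amine-mediated condensation of the aldehyde at the only CH-acidic carbon of the pyranone (C3) gives 11, which the Hantzsch ester reduces by conjugate hydride transfer before a second pyranone can add, so the former formyl carbon becomes the CH2 bridge while the weakly basic medium leaves the β-aryloxy ester untouched.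

Step 7
Reactants: 12 tert-butyl ester from step 6
Product: 13 (S)-3-[3,5-bis(benzyloxy)-2-[(6-ethyl-4-hydroxy-5-methyl-2-oxo-2H-pyran-3-yl)methyl]phenoxy]-3-phenylpropanoic acid
Conditions: CF3CO2H/CH2Cl2 (1:4), Et3SiH (3 equiv), 0 °C → rt; volatiles removed with toluene
Reagents that add atoms: none
Why: Acidolysis of the tert-butyl ester with triethylsilane as cation scavenger, so that the tert-butyl cation is reduced to isobutane and does not alkylate the electron-rich ring; the benzyl ethers, the pyranone and the benzylic aryl ether (deactivated toward ionisation by the β-carboxyl group) are expected to survive cold dilute acid.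

Step 8
Reactants: 13 (S)-3-aryloxy-3-phenylpropanoic acid from step 7
Product: 15 (S)-5,7-bis(benzyloxy)-8-[(6-ethyl-4-hydroxy-5-methyl-2-oxo-2H-pyran-3-yl)methyl]-2-phenylchroman-4-one, via mixed trifluoroacetic anhydride 14 (not isolated)
Conditions: (CF3CO)2O (3 equiv), CH2Cl2, 0 °C; then pH 7 phosphate buffer
Reagents that add atoms: none
Why: Intramolecular Friedel–Crafts acylation: trifluoroacetic anhydride converts the acid into mixed anhydride 14, whose acyl carbon (acylium-like on loss of trifluoroacetate) is attacked by the arene carbon ortho to the ether oxygen and ortho/para to the two benzyloxy groups, and proton loss from the Wheland intermediate forms C4–C4a. The closest known reaction type is the cyclisation of 3-aryloxypropanoic acids to chroman-4-ones with trifluoroacetic anhydride. Ring C closes as a six-membered ring with the C=O bond exocyclic to the closing chain (6-exo-trig on the anhydride carbonyl). No stereocentre is created; C2 is carried through because no bond to it is made or broken, the medium has no base that could open the ring by retro-oxa-Michael elimination, and the β-acyl group disfavours ionisation of the benzylic C–O bond. The selectivity needed is regiochemical (C4a, not the carbon between the two benzyloxy groups) and the substrate fixes it: the other carbon ortho to the ether oxygen already carries the CH2 bridge, the three-atom tether cannot reach the remaining free carbon, the pyranone has no unsubstituted nucleophilic carbon, and any trifluoroacetate formed on its hydroxyl is cleaved on work-up.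

Step 9
Reactants: 15 (S)-5,7-bis(benzyloxy)-8-(pyranonylmethyl)flavanone from step 8
Product: 16 (S)-8-[(6-ethyl-4-hydroxy-5-methyl-2-oxo-2H-pyran-3-yl)methyl]-5,7-dihydroxy-2-phenylchroman-4-one (CNP0326321.1)
Conditions: H2 (1 atm), 10% Pd/C, EtOAc, rt, stopped after uptake of two equivalents
Reagents that add atoms: none
Why: Catalytic hydrogenolysis of the two O-benzyl groups; the O1–C2 bond of ring C, an alkyl aryl ether in a ring, is cleaved much more slowly, and the fully substituted pyranone double bonds and the aryl ketone should not be reduced at atmospheric pressure, so C2 stays (S).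

**Compound list**

1 | pentan-3-one | CCC(=O)CC | starting material
2 | 3-(trimethylsilyloxy)pent-2-ene (E/Z mixture) | CC=C(CC)O[Si](C)(C)C | intermediate
3 | malonyl dichloride | O=C(Cl)CC(=O)Cl | starting material
4 | 4-methyl-3,5-dioxoheptanoyl chloride | CCC(=O)C(C)C(=O)CC(=O)Cl | intermediate (not isolated)
5 | 6-ethyl-4-hydroxy-5-methyl-2H-pyran-2-one | CCc1oc(=O)cc(O)c1C | intermediate
6 | 2,4,6-trihydroxybenzaldehyde | O=Cc1c(O)cc(O)cc1O | starting material
7 | 2,4-bis(benzyloxy)-6-hydroxybenzaldehyde | O=Cc1c(O)cc(OCc2ccccc2)cc1OCc1ccccc1 | intermediate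
8 | tert-butyl 3-oxo-3-phenylpropanoate | CC(C)(C)OC(=O)CC(=O)c1ccccc1 | starting material
9 | tert-butyl (R)-3-hydroxy-3-phenylpropanoate | CC(C)(C)OC(=O)C[C@@H](O)c1ccccc1 | intermediate
10 | tert-butyl (S)-3-[3,5-bis(benzyloxy)-2-formylphenoxy]-3-phenylpropanoate | O=Cc1c(O[C@H](c2ccccc2)CC(=O)OC(C)(C)C)cc(OCc2ccccc2)cc1OCc1ccccc1 | intermediate
11 | tert-butyl (S)-3-[3,5-bis(benzyloxy)-2-[(6-ethyl-5-methyl-2,4-dioxopyran-3-ylidene)methyl]phenoxy]-3-phenylpropanoate (arylidene pyrandione) | CCC1=C(C)C(=O)C(=Cc2c(O[C@H](c3ccccc3)CC(=O)OC(C)(C)C)cc(OCc3ccccc3)cc2OCc2ccccc2)C(=O)O1 | intermediate (not isolated)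
12 | tert-butyl (S)-3-[3,5-bis(benzyloxy)-2-[(6-ethyl-4-hydroxy-5-methyl-2-oxo-2H-pyran-3-yl)methyl]phenoxy]-3-phenylpropanoate | CCc1oc(=O)c(Cc2c(O[C@H](c3ccccc3)CC(=O)OC(C)(C)C)cc(OCc3ccccc3)cc2OCc2ccccc2)c(O)c1C | intermediate
13 | (S)-3-[3,5-bis(benzyloxy)-2-[(6-ethyl-4-hydroxy-5-methyl-2-oxo-2H-pyran-3-yl)methyl]phenoxy]-3-phenylpropanoic acid | CCc1oc(=O)c(Cc2c(O[C@H](c3ccccc3)CC(=O)O)cc(OCc3ccccc3)cc2OCc2ccccc2)c(O)c1C | intermediate
14 | mixed anhydride of acid 13 with trifluoroacetic acid | CCc1oc(=O)c(Cc2c(O[C@H](c3ccccc3)CC(=O)OC(=O)C(F)(F)F)cc(OCc3ccccc3)cc2OCc2ccccc2)c(O)c1C | intermediate (not isolated)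
15 | (S)-5,7-bis(benzyloxy)-8-[(6-ethyl-4-hydroxy-5-methyl-2-oxo-2H-pyran-3-yl)methyl]-2-phenylchroman-4-one | CCc1oc(=O)c(Cc2c(OCc3ccccc3)cc(OCc3ccccc3)c3c2O[C@H](c2ccccc2)CC3=O)c(O)c1C | intermediate
16 | (S)-8-[(6-ethyl-4-hydroxy-5-methyl-2-oxo-2H-pyran-3-yl)methyl]-5,7-dihydroxy-2-phenylchroman-4-one (CNP0326321.1) | CCc1oc(=O)c(Cc2c(O)cc(O)c3c2O[C@H](c2ccccc2)CC3=O)c(O)c1C | target

**Step count and risks**

Total steps: 9. Longest linear sequence: 6 steps (for example 8 → 9 → 10 → 12 → 13 → 15 → 16).

Steps most likely to fail:

1. Step 5 (Mitsunobu etherification). The activated carbinol may undergo β-elimination to the cinnamate faster than the hydrogen-bonded, weakly nucleophilic phenoxide substitutes it, and some configuration may be lost through benzylic ionisation. Fallback, from 7 and back at 13: phenol 7 is coupled under the same Mitsunobu conditions with bought (R)-1-phenylbut-3-en-1-ol F1, a carbinol with no acidifying group to drive elimination, to give (S)-2,4-bis(benzyloxy)-6-[(1-phenylbut-3-en-1-yl)oxy]benzaldehyde F2. Reductive Knoevenagel alkylation of pyranone 5 with F2, run as in step 6, passes through the arylidene pyrandione F3 and gives the homoallyl ether F4. The terminal alkene is then cut by Lemieux–Johnson cleavage (OsO4 cat., NaIO4, 2,6-lutidine, dioxane/water) through the diol F5 to the β-aryloxy aldehyde F6, and Pinnick oxidation (NaClO2, NaH2PO4, 2-methyl-2-butene, tBuOH/water) converts F6 into acid 13.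

2. Step 6 (reductive Knoevenagel alkylation). Condensation of the doubly ortho-substituted, electron-rich aldehyde may be slow, so that the Hantzsch ester is consumed unproductively or a second pyranone adds to the arylidene intermediate. Fallback, from 10 and back at 12: the formyl group is reduced with NaBH4 (THF/MeOH, 0 °C) to the benzylic alcohol F7. This 2,4,6-trioxygenated benzyl alcohol ionises easily and is used for dehydrative C3-benzylation of pyranone 5 under mild Lewis acid catalysis (Sc(OTf)3 5 mol%, MeCN, rt), which gives 12 directly.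

3. Step 8 (ring C closure). Trifluoroacetylation or intermolecular acylation at the free carbon between the benzyloxy groups may compete; acid may scramble the CH2 bridge; and C2 may erode through reversible acid-mediated opening of ring C. Fallback, from 10 and back at 15: the order of bridge formation and ring closure is reversed, so the acylation runs on a formyl-deactivated arene without the pyranone. The tert-butyl ester of 10 is cleaved with CF3CO2H/CH2Cl2 without silane (which would reduce the formyl group) to the formyl acid F8, with loss of isobutene. (CF3CO)2O in CH2Cl2, with a trace of CF3SO3H if needed, converts F8 through the mixed anhydride F9 into (S)-5,7-bis(benzyloxy)-4-oxo-2-phenylchromane-8-carbaldehyde F10, again closing at the only free carbon ortho to the ether oxygen. Reductive Knoevenagel alkylation of pyranone 5 with F10 (L-proline, Hantzsch ester, as in step 6) passes through the arylidene pyrandione F11 and gives 15.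

Further compounds
F1 | step 5 | (R)-1-phenylbut-3-en-1-ol (bought reagent of the fallback) | C=CC[C@@H](O)c1ccccc1
F2 | step 5 | (S)-2,4-bis(benzyloxy)-6-[(1-phenylbut-3-en-1-yl)oxy]benzaldehyde | O=Cc1c(O[C@H](c2ccccc2)CC=C)cc(OCc2ccccc2)cc1OCc1ccccc1
F3 | step 5 | arylidene pyrandione from F2 and 5 | CCC1=C(C)C(=O)C(=Cc2c(O[C@H](c3ccccc3)CC=C)cc(OCc3ccccc3)cc2OCc2ccccc2)C(=O)O1
F4 | step 5 | (S)-3-[[2,4-bis(benzyloxy)-6-[(1-phenylbut-3-en-1-yl)oxy]phenyl]methyl]-6-ethyl-4-hydroxy-5-methyl-2H-pyran-2-one (homoallyl ether) | CCc1oc(=O)c(Cc2c(O[C@H](c3ccccc3)CC=C)cc(OCc3ccccc3)cc2OCc2ccccc2)c(O)c1C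
F5 | step 5 | diol from dihydroxylation of F4 (mixture of epimers at the new carbinol) | CCc1oc(=O)c(Cc2c(O[C@H](c3ccccc3)CC(O)CO)cc(OCc3ccccc3)cc2OCc2ccccc2)c(O)c1C
F6 | step 5 | (S)-3-[3,5-bis(benzyloxy)-2-[(6-ethyl-4-hydroxy-5-methyl-2-oxo-2H-pyran-3-yl)methyl]phenoxy]-3-phenylpropanal | CCc1oc(=O)c(Cc2c(O[C@H](c3ccccc3)CC=O)cc(OCc3ccccc3)cc2OCc2ccccc2)c(O)c1C
F7 | step 6 | tert-butyl (S)-3-[3,5-bis(benzyloxy)-2-(hydroxymethyl)phenoxy]-3-phenylpropanoate | OCc1c(O[C@H](c2ccccc2)CC(=O)OC(C)(C)C)cc(OCc2ccccc2)cc1OCc1ccccc1
F8 | step 8 | (S)-3-[3,5-bis(benzyloxy)-2-formylphenoxy]-3-phenylpropanoic acid | O=Cc1c(O[C@H](c2ccccc2)CC(=O)O)cc(OCc2ccccc2)cc1OCc1ccccc1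
F9 | step 8 | mixed anhydride of F8 with trifluoroacetic acid | O=Cc1c(O[C@H](c2ccccc2)CC(=O)OC(=O)C(F)(F)F)cc(OCc2ccccc2)cc1OCc1ccccc1
F10 | step 8 | (S)-5,7-bis(benzyloxy)-4-oxo-2-phenylchromane-8-carbaldehyde | O=Cc1c(OCc2ccccc2)cc(OCc2ccccc2)c2c1O[C@H](c1ccccc1)CC2=O
F11 | step 8 | arylidene pyrandione from F10 and 5 | CCC1=C(C)C(=O)C(=Cc2c(OCc3ccccc3)cc(OCc3ccccc3)c3c2O[C@H](c2ccccc2)CC3=O)C(=O)O1
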